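## Retrosynthetic overview

1. The last C–C bond made is C2–C3 of the flavanone, which closes ring C. C3 is the methyl carbon of an aryl methyl ketone on ring A. C2 is a benzylic CH2 already bound to O1, and it is raised in the flask to an oxocarbenium ion; a chiral phosphoric acid sets C2 as (R).
2. The enabling feature is that the 4'-OH of ring B is para to C1', the ring carbon that carries C2, and C2 is also bound to the ring oxygen O1. A 4'-hydroxybenzyl aryl ether is therefore dehydrogenated by DDQ at C2 alone to an O-aryl para-quinone methide, and its protonated form is the cation that the acetyl enol attacks.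
3. O1–C2 comes from a Williamson ether synthesis between 2-hydroxy-4,6-bis(benzyloxy)acetophenone and a benzylic bromide. C2 is one oxidation level low, the 4'-oxygen is a silyl ether and all other phenols are benzyl ethers.
4. The biaryl bond from C6' of ring B to C8 of the flavone comes from a Suzuki coupling of 8-iodo-tetra-O-benzylluteolin with a 2-formylarylboronate.
5. Ring order: the flavone rings are bought with luteolin, then the biaryl bond, then ring C of the flavanone; one hydrogenolysis frees the remaining seven hydroxyls.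

Key step: step 12

Remark on the chemistry: the biaryl axis between C6' of ring B and C8 of the flavone carries no descriptor in the target and is taken as not controlled (rotamers are expected to interconvert); C2 is the only stereocentre to be set.
Remark on the chemistry: the target is the (2R) series; the phosphoric acid enantiomer that leads to (2R) is assigned by a test reaction, and its mirror image would give the other series by symmetry.

## Route

Step 1
Reactants: 1 luteolin
Product: 2 5,7,3',4'-tetra-O-benzylluteolin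
Conditions: BnBr (excess), K2CO3, DMF, 80 °C
Reagents that add atoms: benzyl bromide (BrCc1ccccc1)
Why: Williamson O-benzylation, in which the three free phenols react readily and the hydrogen-bonded 5-OH follows on heating with excess halide, so all four oxygens carry a group removable by hydrogenolysis.

Step 2
Reactants: 2 5,7,3',4'-tetra-O-benzylluteolin
Product: 3 8-iodo-5,7,3',4'-tetra-O-benzylluteolin
Conditions: NIS, CF3CO2H (cat.), CH2Cl2/MeCN, 0 °C to rt
Reagents that add atoms: N-iodosuccinimide (O=C1CCC(=O)N1I)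
Why: Electrophilic aromatic iodination, in which the phloroglucinol-type ring A is the most electron-rich arene and fully O-alkylated 5,7-dioxygenated flavones are substituted at C8 (between O1 and the 7-alkoxy group) and not at C6.

Step 3
Reactants: 4 3-(benzyloxy)-4-hydroxybenzaldehyde
Product: 5 3-(benzyloxy)-4-(triisopropylsilyloxy)benzaldehyde
Conditions: TIPSCl, imidazole, DMF, rt
Reagents that add atoms: triisopropylsilyl chloride (CC(C)[Si](Cl)(C(C)C)C(C)C)
Why: Silylation of the only free phenol, which masks the future 4'-oxygen through the base-mediated steps with a group that can later be removed without touching benzyl ethers.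

Step 4
Reactants: 5 3-(benzyloxy)-4-(triisopropylsilyloxy)benzaldehyde
Product: 6 5-(benzyloxy)-2-bromo-4-(triisopropylsilyloxy)benzaldehyde
Conditions: Br2, NaOAc, AcOH, rt
Reagents that add atoms: bromine (BrBr)
Why: Electrophilic aromatic bromination, in which the benzyloxy group directs to its free para position (ortho to the formyl group), as in the bromination of 3,4-dialkoxybenzaldehydes, while the silyloxy group is the weaker donor and is para to the formyl group.

Step 5
Reactants: 6 5-(benzyloxy)-2-bromo-4-(triisopropylsilyloxy)benzaldehyde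
Product: 7 5-(benzyloxy)-2-(4,4,5,5-tetramethyl-1,3,2-dioxaborolan-2-yl)-4-(triisopropylsilyloxy)benzaldehyde
Conditions: B2pin2, PdCl2(dppf), KOAc, 1,4-dioxane, 90 °C
Reagents that add atoms: bis(pinacolato)diboron (CC1(C)OB(OC1(C)C)B1OC(C)(C)C(C)(C)O1)
Why: Miyaura borylation of the aryl bromide, in which the weak acetate base leaves the aldehyde and the aryl silyl ether untouched.

Step 6
Reactants: 3 8-iodo-5,7,3',4'-tetra-O-benzylluteolin; 7 5-(benzyloxy)-2-(4,4,5,5-tetramethyl-1,3,2-dioxaborolan-2-yl)-4-(triisopropylsilyloxy)benzaldehyde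
Product: 8 5-(benzyloxy)-2-(5,7,3',4'-tetra-O-benzylluteolin-8-yl)-4-(triisopropylsilyloxy)benzaldehyde
Conditions: Pd(OAc)2, SPhos, K3PO4, toluene/H2O, 80 °C
Reagents that add atoms: none
Why: Suzuki–Miyaura coupling, for which the dialkylbiarylphosphine ligand is suited to tri-ortho-substituted biaryls and the electron-rich iodide adds readily to zerovalent palladium, while aldehyde, benzyl ethers and the hindered silyl ether tolerate phosphate base.

Step 7
Reactants: 8 5-(benzyloxy)-2-(5,7,3',4'-tetra-O-benzylluteolin-8-yl)-4-(triisopropylsilyloxy)benzaldehyde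
Product: 9 [5-(benzyloxy)-2-(5,7,3',4'-tetra-O-benzylluteolin-8-yl)-4-(triisopropylsilyloxy)phenyl]methanol
Conditions: NaBH4, THF/MeOH, 0 °C
Reagents that add atoms: none
Why: Borohydride reduction, in which the aldehyde is reduced far faster than the vinylogous ester carbonyl of the flavone.

Step 8
Reactants: 9 [5-(benzyloxy)-2-(5,7,3',4'-tetra-O-benzylluteolin-8-yl)-4-(triisopropylsilyloxy)phenyl]methanol
Product: 10 5-(benzyloxy)-2-(5,7,3',4'-tetra-O-benzylluteolin-8-yl)-4-(triisopropylsilyloxy)benzyl bromide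
Conditions: CBr4, PPh3, CH2Cl2, 0 °C
Reagents that add atoms: carbon tetrabromide (BrC(Br)(Br)Br)
Why: Appel reaction, which converts the benzylic alcohol into the bromide under neutral conditions that spare silyl ether, benzyl ethers and flavone.

Step 9
Reactants: 11 2',4',6'-trihydroxyacetophenone
Product: 12 2',4'-bis(benzyloxy)-6'-hydroxyacetophenone
Conditions: BnBr (2.1 equiv), K2CO3, acetone, reflux
Reagents that add atoms: benzyl bromide (BrCc1ccccc1)
Why: Williamson O-benzylation, in which the 4'-hydroxyl and one of the two equivalent ortho hydroxyls react, and the remaining ortho hydroxyl, hydrogen-bonded to the acetyl group, stays free.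

Step 10
Reactants: 10 5-(benzyloxy)-2-(5,7,3',4'-tetra-O-benzylluteolin-8-yl)-4-(triisopropylsilyloxy)benzyl bromide; 12 2',4'-bis(benzyloxy)-6'-hydroxyacetophenone
Product: 13 1-[2,4-bis(benzyloxy)-6-{[5-(benzyloxy)-2-(5,7,3',4'-tetra-O-benzylluteolin-8-yl)-4-(triisopropylsilyloxy)benzyl]oxy}phenyl]ethan-1-one
Conditions: K2CO3, DMF, rt to 40 °C
Reagents that add atoms: none
Why: Williamson ether synthesis (SN2 at a primary benzylic bromide by the remaining phenoxide), which forms the O1–C2 bond of the future ring C while C2 is still a CH2 group.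

Step 11
Reactants: 13 1-[2,4-bis(benzyloxy)-6-{[5-(benzyloxy)-2-(5,7,3',4'-tetra-O-benzylluteolin-8-yl)-4-(triisopropylsilyloxy)benzyl]oxy}phenyl]ethan-1-one
Product: 14 1-[2,4-bis(benzyloxy)-6-{[5-(benzyloxy)-4-hydroxy-2-(5,7,3',4'-tetra-O-benzylluteolin-8-yl)benzyl]oxy}phenyl]ethan-1-one
Conditions: TBAF, AcOH (1:1), THF, 0 °C
Reagents that add atoms: none
Why: Fluoride-mediated desilylation, buffered with acetic acid so that the liberated phenol stays protonated and cannot expel the aryloxide by 1,6-elimination from a 4-oxidobenzyl ether.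

Step 12
Reactants: 14 1-[2,4-bis(benzyloxy)-6-{[5-(benzyloxy)-4-hydroxy-2-(5,7,3',4'-tetra-O-benzylluteolin-8-yl)benzyl]oxy}phenyl]ethan-1-one
Product: 17 (2R)-5,7-bis(benzyloxy)-2-[5-(benzyloxy)-4-hydroxy-2-(5,7,3',4'-tetra-O-benzylluteolin-8-yl)phenyl]chroman-4-one, via para-quinone methide 15 (not isolated), via cyclic enol acetal 16 (not isolated)
Conditions: DDQ (1.0 equiv), 4 Å MS, CH2Cl2, −40 to 0 °C; filtration of the precipitated hydroquinone under argon; then TRIP [3,3'-bis(2,4,6-triisopropylphenyl)-1,1'-binaphthyl-2,2'-diyl hydrogen phosphate] (10 mol %; a single enantiomer, whichever gives 17), CH2Cl2/toluene, −20 °C to rt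
Reagents that add atoms: none
Why: Proposed new method: DDQ abstracts hydride from the one CH2 that is both para to the free 4'-OH of ring B and bound to the aryl ether oxygen, and loss of the phenolic proton gives the O-aryl para-quinone methide 15, a vinylogous aryl formate that should survive removal of the precipitated hydroquinone. The phosphoric acid protonates the dienone oxygen; the resulting 4'-hydroxybenzyl oxocarbenium ion is captured first by the neighbouring acetyl oxygen, which acidifies the methyl group, and proton loss gives the cyclic enol acetal 16 (a 4-methylidene-1,3-benzodioxine, a temporary ring). Acid-mediated re-ionisation of the acetal C2–O bond on the enol side, again assisted by the para-OH, sets free the oxocarbenium ion and the aryl enol within the chiral phosphate, and recombination at carbon closes ring C by a 6-endo-trig attack of the enol carbon C3 on C2 (enol double bond inside the forming ring), which is irreversible and so drains the acetal equilibria to the ketone. The closest known reaction types are the Petasis–Ferrier rearrangement of 4-methylene-1,3-dioxanes to tetrahydropyran-4-ones, its chiral phosphoric acid-catalysed aza variant, and phosphoric acid-catalysed 1,6-additions of enol-type nucleophiles to para-quinone methides; the oxidative entry and the enantioselective oxa version on an aryl ether are new. C2 is the only new stereocentre and is set by the catalyst, whose phosphate bridges the enol OH and the 4'-OH of the cation while the 2,4,6-triisopropylphenyl groups block one face of the planar oxocarbenium ion; the sense of induction has to be established on the first run. The step needs chemoselective oxidation (plain benzyl ethers lack the para-OH and stay intact, and the single equivalent of DDQ is consumed before the acid is added, so the product is not dehydrogenated to a flavone) and C- over O-alkylation (O-alkylation is reversible under the acid, C-alkylation is not).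

Step 13
Reactants: 17 (2R)-5,7-bis(benzyloxy)-2-[5-(benzyloxy)-4-hydroxy-2-(5,7,3',4'-tetra-O-benzylluteolin-8-yl)phenyl]chroman-4-one
Product: 18 (2R)-2-[4,5-dihydroxy-2-(luteolin-8-yl)phenyl]-5,7-dihydroxychroman-4-one (the target, CNP0228504.1)
Conditions: H2 (1 atm), Pd/C, THF/MeOH, rt
Reagents that add atoms: none
Why: Catalytic hydrogenolysis of the seven aryl benzyl ethers under neutral conditions, which should not epimerise C2 (no base, so no retro-oxa-Michael opening) and should leave the flavone C2=C3 bond and the flavanone C2–O1 bond intact at one atmosphere.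

## Compound list

1 | luteolin (5,7,3',4'-tetrahydroxyflavone) | O=c1cc(-c2ccc(O)c(O)c2)oc2cc(O)cc(O)c12 | starting material
2 | 5,7,3',4'-tetra-O-benzylluteolin | O=c1cc(-c2ccc(OCc3ccccc3)c(OCc3ccccc3)c2)oc2cc(OCc3ccccc3)cc(OCc3ccccc3)c12 | intermediate
3 | 8-iodo-5,7,3',4'-tetra-O-benzylluteolin | O=c1cc(-c2ccc(OCc3ccccc3)c(OCc3ccccc3)c2)oc2c(I)c(OCc3ccccc3)cc(OCc3ccccc3)c12 | intermediate
4 | 3-(benzyloxy)-4-hydroxybenzaldehyde | O=Cc1ccc(O)c(OCc2ccccc2)c1 | starting material
5 | 3-(benzyloxy)-4-(triisopropylsilyloxy)benzaldehyde | O=Cc1ccc(O[Si](C(C)C)(C(C)C)C(C)C)c(OCc2ccccc2)c1 | intermediate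
6 | 5-(benzyloxy)-2-bromo-4-(triisopropylsilyloxy)benzaldehyde | O=Cc1cc(OCc2ccccc2)c(O[Si](C(C)C)(C(C)C)C(C)C)cc1Br | intermediate
7 | 5-(benzyloxy)-2-(4,4,5,5-tetramethyl-1,3,2-dioxaborolan-2-yl)-4-(triisopropylsilyloxy)benzaldehyde | O=Cc1cc(OCc2ccccc2)c(O[Si](C(C)C)(C(C)C)C(C)C)cc1B1OC(C)(C)C(C)(C)O1 | intermediate
8 | 5-(benzyloxy)-2-(5,7,3',4'-tetra-O-benzylluteolin-8-yl)-4-(triisopropylsilyloxy)benzaldehyde | O=Cc1cc(OCc2ccccc2)c(O[Si](C(C)C)(C(C)C)C(C)C)cc1-c1c(OCc2ccccc2)cc(OCc2ccccc2)c2c(=O)cc(-c3ccc(OCc4ccccc4)c(OCc4ccccc4)c3)oc12 | intermediate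
9 | [5-(benzyloxy)-2-(5,7,3',4'-tetra-O-benzylluteolin-8-yl)-4-(triisopropylsilyloxy)phenyl]methanol | OCc1cc(OCc2ccccc2)c(O[Si](C(C)C)(C(C)C)C(C)C)cc1-c1c(OCc2ccccc2)cc(OCc2ccccc2)c2c(=O)cc(-c3ccc(OCc4ccccc4)c(OCc4ccccc4)c3)oc12 | intermediate
10 | 5-(benzyloxy)-2-(5,7,3',4'-tetra-O-benzylluteolin-8-yl)-4-(triisopropylsilyloxy)benzyl bromide | BrCc1cc(OCc2ccccc2)c(O[Si](C(C)C)(C(C)C)C(C)C)cc1-c1c(OCc2ccccc2)cc(OCc2ccccc2)c2c(=O)cc(-c3ccc(OCc4ccccc4)c(OCc4ccccc4)c3)oc12 | intermediate
11 | 2',4',6'-trihydroxyacetophenone | CC(=O)c1c(O)cc(O)cc1O | starting material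
12 | 2',4'-bis(benzyloxy)-6'-hydroxyacetophenone | CC(=O)c1c(O)cc(OCc2ccccc2)cc1OCc1ccccc1 | intermediate
13 | 1-[2,4-bis(benzyloxy)-6-{[5-(benzyloxy)-2-(5,7,3',4'-tetra-O-benzylluteolin-8-yl)-4-(triisopropylsilyloxy)benzyl]oxy}phenyl]ethan-1-one | CC(=O)c1c(OCc2ccccc2)cc(OCc2ccccc2)cc1OCc1cc(OCc2ccccc2)c(O[Si](C(C)C)(C(C)C)C(C)C)cc1-c1c(OCc2ccccc2)cc(OCc2ccccc2)c2c(=O)cc(-c3ccc(OCc4ccccc4)c(OCc4ccccc4)c3)oc12 | intermediate
14 | 1-[2,4-bis(benzyloxy)-6-{[5-(benzyloxy)-4-hydroxy-2-(5,7,3',4'-tetra-O-benzylluteolin-8-yl)benzyl]oxy}phenyl]ethan-1-one | CC(=O)c1c(OCc2ccccc2)cc(OCc2ccccc2)cc1OCc1cc(OCc2ccccc2)c(O)cc1-c1c(OCc2ccccc2)cc(OCc2ccccc2)c2c(=O)cc(-c3ccc(OCc4ccccc4)c(OCc4ccccc4)c3)oc12 | intermediate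
15 | para-quinone methide: 4-{[2-acetyl-3,5-bis(benzyloxy)phenoxy]methylidene}-2-(benzyloxy)-5-(5,7,3',4'-tetra-O-benzylluteolin-8-yl)cyclohexa-2,5-dien-1-one, aryloxy group anti to the ring carbon that bears the flavone | CC(=O)c1c(OCc2ccccc2)cc(OCc2ccccc2)cc1O/C=C1\C=C(OCc2ccccc2)C(=O)C=C1c1c(OCc2ccccc2)cc(OCc2ccccc2)c2c(=O)cc(-c3ccc(OCc4ccccc4)c(OCc4ccccc4)c3)oc12 | intermediate (not isolated)
16 | cyclic enol acetal: racemic 5,7-bis(benzyloxy)-2-[5-(benzyloxy)-4-hydroxy-2-(5,7,3',4'-tetra-O-benzylluteolin-8-yl)phenyl]-4-methylidene-4H-1,3-benzodioxine | C=C1OC(c2cc(OCc3ccccc3)c(O)cc2-c2c(OCc3ccccc3)cc(OCc3ccccc3)c3c(=O)cc(-c4ccc(OCc5ccccc5)c(OCc5ccccc5)c4)oc23)Oc2cc(OCc3ccccc3)cc(OCc3ccccc3)c21 | intermediate (not isolated)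
17 | (2R)-5,7-bis(benzyloxy)-2-[5-(benzyloxy)-4-hydroxy-2-(5,7,3',4'-tetra-O-benzylluteolin-8-yl)phenyl]chroman-4-one | O=C1C[C@H](c2cc(OCc3ccccc3)c(O)cc2-c2c(OCc3ccccc3)cc(OCc3ccccc3)c3c(=O)cc(-c4ccc(OCc5ccccc5)c(OCc5ccccc5)c4)oc23)Oc2cc(OCc3ccccc3)cc(OCc3ccccc3)c21 | intermediate
18 | (2R)-2-[4,5-dihydroxy-2-(luteolin-8-yl)phenyl]-5,7-dihydroxychroman-4-one, i.e. (2R)-eriodictyol joined through C6' to C8 of luteolin | O=C1C[C@H](c2cc(O)c(O)cc2-c2c(O)cc(O)c3c(=O)cc(-c4ccc(O)c(O)c4)oc23)Oc2cc(O)cc(O)c21 | target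

## Step count and risks

Total step count: 13. Longest linear sequence: 10 steps (steps 3, 4, 5, 6, 7, 8, 10, 11, 12 and 13).

Steps most likely to fail:

Step 12 (the proposed new method). The recombination may proceed with poor facial selectivity, the oxocarbenium ion may be cleaved hydrolytically by traces of water, or the sequence may stall at the acetal stage. The fallback uses the classical chalcone route and a resolution. It sets out from aldehyde 8 and ketone 12 and comes back at 17. Amine-mediated Claisen–Schmidt condensation (pyrrolidine, MeOH/THF, 50 °C) should give the (E)-2'-hydroxychalcone F1, which under the same conditions should close ring C through the O1–C2 bond by oxa-Michael addition to the racemic silyl-protected flavanone F2. Buffered desilylation (TBAF, AcOH, THF, 0 °C) should then give the racemic flavanone F3, and preparative HPLC on a chiral stationary phase should separate 17 from its (2S)-enantiomer F4.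

Step 6. The ortho-formyl boronate may be lost by protodeboronation before it transmetalates onto the doubly ortho-substituted arylpalladium species, and the aryl silyl ether may be cleaved by the aqueous base. The fallback replaces the base-dependent boron transfer by a neutral tin transfer. It sets out from bromide 6 and iodide 3 and comes back at 8. Stannylation of 6 (Me3SnSnMe3, Pd(PPh3)4, toluene, 100 °C) should give the arylstannane F5, and Stille coupling of this with 3 (Pd(PPh3)4, CuI, DMF, 90 °C, no base and no fluoride) should give 8.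

Step 13. The flavone C2=C3 bond may be over-reduced, the benzylic C2–O1 bond of the flavanone may be opened by hydrogenolysis, or the hindered benzyl ethers next to the carbonyl groups may be removed incompletely. The fallback is a non-reductive cleavage: it sets out from 17 and comes back at 18 directly, with BCl3 and pentamethylbenzene as cation scavenger in CH2Cl2 at −78 °C; no further compound arises (F0).

Further compounds
F1 | step 12 | (E)-1-[2,4-bis(benzyloxy)-6-hydroxyphenyl]-3-[5-(benzyloxy)-2-(5,7,3',4'-tetra-O-benzylluteolin-8-yl)-4-(triisopropylsilyloxy)phenyl]prop-2-en-1-one | O=C(/C=C/c1cc(OCc2ccccc2)c(O[Si](C(C)C)(C(C)C)C(C)C)cc1-c1c(OCc2ccccc2)cc(OCc2ccccc2)c2c(=O)cc(-c3ccc(OCc4ccccc4)c(OCc4ccccc4)c3)oc12)c1c(O)cc(OCc2ccccc2)cc1OCc1ccccc1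
F2 | step 12 | racemic 5,7-bis(benzyloxy)-2-[5-(benzyloxy)-2-(5,7,3',4'-tetra-O-benzylluteolin-8-yl)-4-(triisopropylsilyloxy)phenyl]chroman-4-one | O=C1CC(c2cc(OCc3ccccc3)c(O[Si](C(C)C)(C(C)C)C(C)C)cc2-c2c(OCc3ccccc3)cc(OCc3ccccc3)c3c(=O)cc(-c4ccc(OCc5ccccc5)c(OCc5ccccc5)c4)oc23)Oc2cc(OCc3ccccc3)cc(OCc3ccccc3)c21
F3 | step 12 | racemic 5,7-bis(benzyloxy)-2-[5-(benzyloxy)-4-hydroxy-2-(5,7,3',4'-tetra-O-benzylluteolin-8-yl)phenyl]chroman-4-one | O=C1CC(c2cc(OCc3ccccc3)c(O)cc2-c2c(OCc3ccccc3)cc(OCc3ccccc3)c3c(=O)cc(-c4ccc(OCc5ccccc5)c(OCc5ccccc5)c4)oc23)Oc2cc(OCc3ccccc3)cc(OCc3ccccc3)c21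
F4 | step 12 | (2S)-5,7-bis(benzyloxy)-2-[5-(benzyloxy)-4-hydroxy-2-(5,7,3',4'-tetra-O-benzylluteolin-8-yl)phenyl]chroman-4-one | O=C1C[C@@H](c2cc(OCc3ccccc3)c(O)cc2-c2c(OCc3ccccc3)cc(OCc3ccccc3)c3c(=O)cc(-c4ccc(OCc5ccccc5)c(OCc5ccccc5)c4)oc23)Oc2cc(OCc3ccccc3)cc(OCc3ccccc3)c21
F5 | step 6 | 5-(benzyloxy)-4-(triisopropylsilyloxy)-2-(trimethylstannyl)benzaldehyde | O=Cc1cc(OCc2ccccc2)c(O[Si](C(C)C)(C(C)C)C(C)C)cc1[Sn](C)(C)C
F0 | step 13 | none | none
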